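A direct plan would build the pyrrole ring onto a finished polybromobenzene. 1,2,4,5-Tetrabromobenzene A1 would be formylated by bromine–magnesium exchange to 2,4,5-tribromobenzaldehyde A2. A non-stabilised N-methyl azomethine ylide would be added to the aldehyde and the adduct hydrolysed to 2-(methylamino)-1-(2,4,5-tribromophenyl)ethan-1-ol A3. N-Arylation with CuI and dehydration would close the ring to 5,6-dibromo-1-methyl-1H-indole A4, and NBS would then brominate C3. Its weakest operations would be:
(a) the ylide addition to the aldehyde, a capricious decarboxylative cycloaddition that would spend a step on a carbinol stereocentre only to erase it;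
(b) the N-arylative ring closure, which would have to single out one of three aryl C–Br bonds and would leave oligomerisation by intermolecular N-arylation, and the fate of a sensitive indolin-3-ol, to chance;
(c) the electrophilic bromination of the finished indole, where over-bromination at C2 and the lability of 3-bromoindoles would put the most precious material at risk.

**Plan of the new route**
The retrosynthesis cuts C3a–C4 and C7–C7a, so the whole benzene ring is removed as a four-carbon unit. The pyrrole ring is present from the start and the benzene ring arises last, by a Diels–Alder reaction of 3,4-dibromothiophene 1,1-dioxide with the C2=C3 bond of 3,4-dibromo-1-methylpyrrole, followed in the same flask by loss of SO2 and HBr. The enabling feature is that the carbocycle is a symmetric C4H–C5Br–C6Br–C7H unit and the pyrrole bromine sits at C3, next to the fusion carbon C3a. The target is therefore the adduct of two C2v-symmetric partners minus SO2 and HBr, and the extra bromine placed at C3a is the leaving group that aromatises the new ring. No C–N bond is made on a haloarene, no stereocentre outlives the flask, no regiochemical choice exists, and no indole is ever brominated.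

Key step: step 4

Assumption: 1-(triisopropylsilyl)pyrrole and 3,4-dibromothiophene are taken as commercial. The target has no stereocentre; intermediates 7 and 8 are racemic and are written as one enantiomer.

**Step 1**
Reactants: 1 1-(triisopropylsilyl)-1H-pyrrole
Product: 2 3,4-dibromo-1-(triisopropylsilyl)-1H-pyrrole
Conditions: NBS (2.05 equiv), THF, −78 °C → rt, dark
Reagents that add atoms: N-bromosuccinimide, O=C1CCC(=O)N1Br
Why: Electrophilic aromatic bromination in which the bulky triisopropylsilyl group shields both α-positions, so that the two bromines should enter the β-positions C3 and C4 one after the other.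

**Step 2**
Reactants: 2 3,4-dibromo-1-(triisopropylsilyl)-1H-pyrrole
Product: 4 3,4-dibromo-1-methyl-1H-pyrrole, via 3,4-dibromo-1H-pyrrole 3 (not isolated)
Conditions: Bu4NF (1.1 equiv), THF, 0 °C, 15 min; extractive work-up, crude 3 used at once; NaH (1.3 equiv), MeI (1.5 equiv), DMF, 0 °C → rt
Reagents that add atoms: iodomethane, CI
Why: Fluoride-induced N–Si cleavage followed by SN2 N-methylation of the sodium pyrrolide, with the acid- and air-sensitive NH-pyrrole carried on without storage.

**Step 3**
Reactants: 5 3,4-dibromothiophene
Product: 6 3,4-dibromothiophene 1,1-dioxide
Conditions: urea·H2O2 (4 equiv), (CF3CO)2O (5 equiv), MeCN, 0 °C → rt; poured onto ice/aq. NaHCO3, extracted, crystallised, kept at −20 °C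
Reagents that add atoms: hydrogen peroxide (used as its urea adduct), OO
Why: S-Oxidation of an electron-poor thiophene by trifluoroperacetic acid made in the flask, in which the S-oxide should be oxidised faster than the thiophene and the two β-halogens should slow the [4+2] self-dimerisation enough for the dioxide to be isolated, as is usual for 3,4-dihalothiophene 1,1-dioxides.

**Step 4**
Reactants: 4 3,4-dibromo-1-methyl-1H-pyrrole; 6 3,4-dibromothiophene 1,1-dioxide
Product: 9 3,5,6-tribromo-1-methyl-1H-indole, via sulfone-bridged cycloadduct 7 (not isolated), via 3,3a,5,6-tetrabromo-1-methyl-3a,7a-dihydro-1H-indole 8 (not isolated)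
Conditions: 4 (3 equiv), 6 (1 equiv, added by syringe pump over 6 h), NaHCO3 powder (3 equiv), chlorobenzene, 120 °C, slow Ar stream, dark; excess 4 recovered
Reagents that add atoms: none
Why: Proposed new method: the electron-poor, cyclic s-cis diene 6 should undergo an inverse-electron-demand Diels–Alder reaction with the enamine-like C2=C3 bond of 4, the leading bond forming between the unsubstituted pyrrole α-carbon and a diene terminus, to give the bridged sulfone 7, which should extrude SO2 by a cheletropic retro-reaction under the same conditions to the cis-fused dihydroindole 8; in 8 the C3a–Br bond is tertiary, doubly allylic and vinylogously conjugated to nitrogen, so it should ionise readily and loss of the C7a proton (E1) should deliver the benzene ring without any oxidant. The closest known reaction types are the benzannulations of halogenated thiophene 1,1-dioxides with alkenes and haloalkenes (Diels–Alder reaction, SO2 loss, then HX loss) and the use of pyrrole and indole C2=C3 bonds as 2π partners towards electron-poor dienes such as 1,2,4,5-tetrazines; their combination on a β-bromopyrrole is new. The six-membered ring is closed by an intermolecular [4+2] cycloaddition that forms C3a–C4 and C7–C7a suprafacially on both partners, the five-membered ring being present beforehand. The two stereocentres of 8 (C3a and C7a, cis by the suprafacial addition, racemic) are both erased in the elimination, so no stereocontrol is required. The only selectivity needed is chemoselectivity, namely cross-cycloaddition ahead of self-dimerisation of 6 and ahead of a second annulation on the C2=C3 bond of the product, and it is secured by a low stationary concentration of 6 in an excess of 4, while regiochemistry cannot arise because both partners are C2v-symmetric; solid NaHCO3 removes the HBr that would otherwise degrade the bromopyrrole and the 3-bromoindole.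

**Compound list**
1 | 1-(triisopropylsilyl)-1H-pyrrole | CC(C)[Si](C(C)C)(C(C)C)n1cccc1 | starting material
2 | 3,4-dibromo-1-(triisopropylsilyl)-1H-pyrrole | CC(C)[Si](C(C)C)(C(C)C)n1cc(Br)c(Br)c1 | intermediate
3 | 3,4-dibromo-1H-pyrrole | Brc1c[nH]cc1Br | intermediate
4 | 3,4-dibromo-1-methyl-1H-pyrrole | Cn1cc(Br)c(Br)c1 | intermediate
5 | 3,4-dibromothiophene | Brc1cscc1Br | starting material
6 | 3,4-dibromothiophene 1,1-dioxide | O=S1(=O)C=C(Br)C(Br)=C1 | intermediate
7 | 3,3a,5,6-tetrabromo-1-methyl-3a,4,7,7a-tetrahydro-1H-4,7-epithioindole 8,8-dioxide (racemic, cis ring fusion, bridgehead orientation not defined) | CN1C=C(Br)[C@]2(Br)[C@H]1C1C(Br)=C(Br)C2S1(=O)=O | intermediate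
8 | 3,3a,5,6-tetrabromo-1-methyl-3a,7a-dihydro-1H-indole (racemic, cis-fused) | CN1C=C(Br)[C@@]2(Br)C=C(Br)C(Br)=C[C@@H]12 | intermediate
9 | 3,5,6-tribromo-1-methyl-1H-indole | Cn1cc(Br)c2cc(Br)c(Br)cc21 | target

**Step count and risks**
Total step count: 4. Longest linear sequence: 3 steps (steps 1, 2 and 4); step 3 is a one-step branch.

Steps most likely to fail:

1. Step 4 (Proposed new method). The aromatic C2=C3 bond of the pyrrole may not engage before 6 is used up by self-dimerisation. Bond formation at the α-carbon may be followed by proton loss (conjugate substitution) instead of ring closure. The product may be annulated a second time at its own C2=C3 bond. The fallback uses known chemistry and closes the benzene ring by Bergman cycloaromatisation, the established route from ortho-bis(bromoethynyl)arenes to ortho-dibromoarenes. It sets out from 4. Vilsmeier–Haack formylation (POCl3, DMF, then aqueous base) would give a single aldehyde, 3,4-dibromo-1-methyl-1H-pyrrole-2-carbaldehyde F1, because both α-positions are equivalent. Sonogashira coupling with ethynyltrimethylsilane (Pd(PPh3)2Cl2, CuI, Et3N, THF, 45 °C) should take place at the C3–Br bond, which is conjugated to the formyl group, and give 4-bromo-1-methyl-3-[(trimethylsilyl)ethynyl]-1H-pyrrole-2-carbaldehyde F2. Ohira–Bestmann homologation (dimethyl (1-diazo-2-oxopropyl)phosphonate, K2CO3, MeOH) with concomitant desilylation would give 4-bromo-2,3-diethynyl-1-methyl-1H-pyrrole F3. Deprotonation with LiN(SiMe3)2 and bromination with NBS at −78 °C would give 4-bromo-2,3-bis(bromoethynyl)-1-methyl-1H-pyrrole F4. Heating F4 at 180 °C in chlorobenzene with an excess of 1,4-cyclohexadiene should form the C5–C6 bond between the two bromine-bearing alkyne carbons and cap C4 and C7 with hydrogen. The fallback comes back to the route at 9.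

2. Step 3. The oxidation may stall at the S-oxide, which dimerises, or the dioxide may dimerise while it is concentrated and stored. The fallback blocks the α-positions before oxidation. It sets out from 5. Double deprotonation and silylation (LiN(i-Pr)2, Me3SiCl, THF, −78 °C) would give 3,4-dibromo-2,5-bis(trimethylsilyl)thiophene F5. Oxidation with mCPBA would give the sterically protected 3,4-dibromo-2,5-bis(trimethylsilyl)thiophene 1,1-dioxide F6. Fluoride-induced protodesilylation (Bu4NF buffered with AcOH, THF, −20 °C), favoured because the α-sulfonyl vinyl carbon is a good leaving group from silicon, would release the diene shortly before use. The fallback comes back to the route at 6.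

3. Step 2. The NH-pyrrole may oligomerise under the influence of acid, air or light between desilylation and methylation. The fallback sets the bromine pattern on a pyrrole that already carries the methyl group. It sets out from 1. One-pot fluoride-induced exchange of silyl for methyl (Bu4NF, MeI, THF) would give 1-methyl-1H-pyrrole F7, which is also an article of commerce. Exhaustive bromination (NBS, 4.1 equiv, THF, −78 °C → rt) would give 2,3,4,5-tetrabromo-1-methyl-1H-pyrrole F8. Two rounds of α-selective bromine–lithium exchange (n-BuLi, THF, −78 °C, then MeOH) would remove the two α-bromines, in analogy to the classical reduction of tetrabromothiophene to 3,4-dibromothiophene. The fallback comes back to the route at 4.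

**Further compounds**
F1 | step 4 | 3,4-dibromo-1-methyl-1H-pyrrole-2-carbaldehyde | Cn1cc(Br)c(Br)c1C=O
F2 | step 4 | 4-bromo-1-methyl-3-[(trimethylsilyl)ethynyl]-1H-pyrrole-2-carbaldehyde | Cn1cc(Br)c(C#C[Si](C)(C)C)c1C=O
F3 | step 4 | 4-bromo-2,3-diethynyl-1-methyl-1H-pyrrole | Cn1cc(Br)c(C#C)c1C#C
F4 | step 4 | 4-bromo-2,3-bis(bromoethynyl)-1-methyl-1H-pyrrole | Cn1cc(Br)c(C#CBr)c1C#CBr
F5 | step 3 | 3,4-dibromo-2,5-bis(trimethylsilyl)thiophene | C[Si](C)(C)c1sc([Si](C)(C)C)c(Br)c1Br
F6 | step 3 | 3,4-dibromo-2,5-bis(trimethylsilyl)thiophene 1,1-dioxide | C[Si](C)(C)C1=C(Br)C(Br)=C([Si](C)(C)C)S1(=O)=O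
F7 | step 2 | 1-methyl-1H-pyrrole | Cn1cccc1
F8 | step 2 | 2,3,4,5-tetrabromo-1-methyl-1H-pyrrole | Cn1c(Br)c(Br)c(Br)c1Br
A1 | direct plan | 1,2,4,5-tetrabromobenzene | Brc1cc(Br)c(Br)cc1Br
A2 | direct plan | 2,4,5-tribromobenzaldehyde | O=Cc1cc(Br)c(Br)cc1Br
A3 | direct plan | 2-(methylamino)-1-(2,4,5-tribromophenyl)ethan-1-ol (racemic) | CNCC(O)c1cc(Br)c(Br)cc1Br
A4 | direct plan | 5,6-dibromo-1-methyl-1H-indole | Cn1ccc2cc(Br)c(Br)cc21
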